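If the 3 sites of the substrate were alike and independent, each taken up by partner with a small chance p, double product would stand at 3 times the square of p and tris adduct at the cube of p. So a reading D of double product gives a statistical tris adduct: take the square root of D divided by 3 and cube it. Use this as the zero of the scale.

| flask | substrate | partner | remark | time |
|---|---|---|---|---|
| Wednesday's | 0.048 M | 0.070 M | run made earlier |  |
| Sunday's | 0.048 M | 0.11 M | run made earlier |  |
| Friday's | 0.072 M | 0.14 M | run made earlier |  |
| flask | 0.048 M | 0.140 M |  | 3.0 min |

| run | time / min | double product / % | tris adduct / % |
|---|---|---|---|
| Wednesday's | 0.500 | 0.9 | 0.1 |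
| Wednesday's | 1.00 | 1.9 | 0.7 |
| Wednesday's | 1.33 | 3.4 | 0.2 |
| Wednesday's | 2.00 | 3.3 | 1.0 |
| Wednesday's | 2.50 | 4.0 | 0.8 |
| Sunday's | 0.200 | 0.6 | 0 |
| Sunday's | 0.333 | 1.2 | 0 |
| Sunday's | 0.667 | 3.3 | 0.5 |
| Sunday's | 1.33 | 6.5 | 1.8 |
| Sunday's | 2.50 | 7.8 | 2.2 |
| Friday's | 0.200 | 1.0 | 0.4 |
| Friday's | 0.667 | 4.3 | 1.2 |
| Friday's | 1.00 | 5.9 | 1.5 |
| Friday's | 1.50 | 7.0 | 2.2 |
| Friday's | 2.50 | 8.7 | 2.9 |

(scatter of a reading: 0.3 percentage points)

- equivalents of partner to substrate, everything else as given, that leave most double product at 3.0 min
- the amount of double product then, in percent of the substrate charged
- the amount of double product with the amounts as given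

- for released group the idle adduct is counted in
- reactions considered so far: partner -> decomposed reagent; tris adduct + released group -> side product; substrate + partner -> mono adduct + released group; partner + released group <-> idle adduct; partner + double product -> tris adduct + released group; partner + mono adduct -> double product + released group

Read the last row of each run, at 2.50 min. Wednesday's run gives tris adduct at 5.20 times its statistical amount, though a scatter of 0.3 percentage points on 0.8% makes this reading loose. Sunday's run, with more partner, gives 5.25. Friday's run, with more of both charges, gives 5.87. Double product grew by a factor of 2.17 down these rows, yet the ratio read stayed between 5.20 and 5.87. Keep the mean, 5.44, as the tris excess, the measured tris adduct over its statistical amount. It stands above 1, so expect tris adduct to accompany double product at this multiple of its statistical amount. My reckoning stops there: it links the two products but gives no yield.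

The forecast expects that in the flask “free partner stays higher than in any run”. It gives 12.5% as charged, and 16% at 4.7 equiv.

The flask gives 10.6% as charged, and 18.0% at 7.03 equiv, which is 1.50 times the forecast's equivalents.

    partner → decomposed reagent (k = 0.0131 /s)
    tris adduct + released group → side product (k = 0.113 /M/s)
    substrate + partner → mono adduct + released group (k = 0.0849 /M/s)
    partner + released group ⇌ idle adduct, settled at all times (K = 41.8 /M)
    partner + double product → tris adduct + released group (k = 0.176 /M/s)
    partner + mono adduct → double product + released group (k = 0.123 /M/s)

In the flask, 10.6% of double product and the tris excess give 3.63% of tris adduct, and the flask holds more, 4.64%. Partner is the limiting reagent there, with 5.5% of its charge still there, unbound, against 55% of the substrate. The same flask without the turning of partner into decomposed reagent reaches 17.5% of double product, not 10.6%. In the neighbour charged with 0.035 M of partner, 1.45% of double product and the tris excess give 0.183% of tris adduct; the computed amount is 0.159%.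

Readings and results stem from a simulated flask for an exercise, noise included.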